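## Analysis of the target

The target 20 is a 3-alkylphthalide: a benzene ring fused to a five-membered lactone (C1 carbonyl, O2, C3, C3a, C7a). It carries a methoxy group at C7 beside the lactone carbonyl, a free phenol at C5, hydrogens at C4 and C6, and a fourteen-carbon chain (C1'–C14') on C3 with a ketone at C10' and a secondary alcohol at C13'. The two stereocentres, C3 (S) and C13' (S), are separated by ten chain atoms, so neither can steer the other and each must be set independently. Sensitive sites are the lactone (nucleophiles, strong base), the C3–H bond (benzylic and next to oxygen, so liable to epimerise under base), the phenol, and the 1,4-hydroxy ketone, which can close to a hemiketal and lose water. The difficulty lies in the 1,2,3,5-tetrasubstituted arene with two differently capped oxygens, where a late selective demethylation would attack the C7 ether beside the carbonyl rather than C5, and in an oxygen-bearing benzylic stereocentre whose other substituent is an unfunctionalised alkyl chain. The plan rests on the fact that C3a and C7a are neighbours, C3a holding the sp3 carbon C3 and C7a the carbonyl carbon C1, with the methoxy group on C7 beside C7a. That is the pattern left when a carbon nucleophile adds to a 3-methoxyaryne at the carbon away from the methoxy group and the aryl anion formed beside the methoxy group captures a carbon electrophile. Because C3 also carries O2, the nucleophile can be an oxygen-substituted carbanion whose O-carbamoyl group is itself that electrophile; and the 1,4 spacing of the C10' ketone and C13' hydroxyl is what hydration of a homopropargylic alcohol delivers.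

## Retrosynthetic reasoning

**20 ⇒ 18.** The C10' ketone is traced back to a C10'≡C11' alkyne. A ketone would not survive the alkyllithium bases needed earlier, whereas an internal alkyne should. The C13' hydroxyl, three atoms from C10', should direct the oxygen to C10' through the cyclic enol ether 19, so the forward reaction has to be a hydroxyl-directed hydration and nothing more.

**18 ⇒ 17.** Both hydroxyl groups are capped as triisopropylsilyl ethers. The phenol ether must withstand alkyllithiums and shield the ring positions beside it; the chain ether must withstand the same bases and hot acid. One fluoride treatment should remove both.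

**17 ⇒ 9 + 11.** The bonds C3–C3a and C7a–C1 are cut, and the lactone C1–O2 link is traced to the O–C(=O) unit of carbamate 9. The cut is made here because both bonds sit on adjacent ring carbons, and 9 already holds C3, O2 and C1 in the right order and oxidation state. The arene 11 is then a simple, purchasable pattern in which fluorine marks C3a. Forward, a chiral diamine–alkyllithium base must remove one enantiotopic proton of 9 to give 12, and 11 must be metalated between F and OMe (13) and release aryne 14. Carbanion 12 must then add at the aryne carbon remote from OMe to give 15, the aryl anion must take over the carbamoyl group to give 16 after protonation, and acid must close the lactone. Two fragments of similar size are joined, and the ring, two carbon–carbon bonds and the C3 stereocentre arise together.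

**9 ⇒ 4 + 7.** The sp3–sp bond C9'–C10' is cut. This places the alkyne exactly where the ketone is needed and divides the chain into an achiral C10 bromide that already carries the carbamate (4) and a small chiral alkyne (7). Forward, the lithium acetylide 8 of 7 has to displace a primary bromide without touching the hindered carbamate.

**7 ⇒ 6 ⇒ 5.** Removal of the silyl group gives alkynol 6, and cutting C11'–C12' leads to epoxide 5 and a two-carbon acetylide. The C13' stereocentre is thereby taken from the chiral pool, and the forward opening at the unsubstituted epoxide carbon does not touch it.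

**4 ⇒ 1 + 2.** The carbamate C–O bond is cut to bromo alcohol 1 and carbamoyl chloride 2. Forward, the alcohol must be acylated without loss of the bromide.

**11 ⇒ 10.** Silylation of phenol 10, which is bought with fluorine, methoxy and hydroxyl already in the 1,3,5 relationship.

## Alternatives that were turned down

**Alternative 1: benzene and lactone assembled together by [2+2+2] cyclotrimerization.**
- *Disconnection and key step.* The arene is cut at C7a–C3a, C4–C5 and C6–C7. With Cp*RuCl(cod) as catalyst, the ester-tethered diyne A2 (an (S)-propargylic 3-iodopropiolate) would combine with alkyne A3 to give iodo boryl phthalide A1.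
- *For it.* The reaction class is established, the meta relation of iodine and boron is predictable, no cryogenic organolithium is needed, and C3 is set beforehand by a standard asymmetric synthesis of a propargylic alcohol. On precedent for the key step it is stronger than the chosen route.
- *Against it.* Neither iodine nor boron belongs to the target. C7–I must become C7–OMe by a copper-mediated methoxylation under alkoxide conditions that threaten the lactone, the C3–H bond and the ketone, and C5–B must be oxidised, so at least three steps follow the key step instead of two. The ester tether prefers a conformation that holds the two alkynes apart, and A2 needs a chain aldehyde that already carries the ketone plus a labile iodopropiolate ester.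
- *Comparison.* The chosen route offers an arene bought with both oxygens in place and correctly differentiated, so no carbon–heteroatom exchange is needed on the finished, base-sensitive phthalide.

**Alternative 2: alkyne coupling, oxycyclization to an ylidenephthalide, then hydrogenation.**
- *Disconnection and key step.* C3a–C3 and O2–C3 are cut. Pd(PPh3)2Cl2 and CuI with triethylamine would couple bromo acid A5 with terminal alkyne A6, and the carboxylate would add to the new alkyne in the 5-exo sense to give (Z)-ylidenephthalide A4.
- *For it.* Every operation has close precedent, the fragments are modular and the conditions are mild. On reliability of the individual reactions it is stronger than the chosen route.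
- *Against it.* The 6-endo closure to the isomeric six-membered lactone competes when the alkyne carries an alkyl group. A5 is a doubly ortho-substituted benzoic acid that is slow in oxidative addition and must itself be made by a regioselective bromination. Most importantly, C3 is still flat in A4 and must be created afterwards by a face-selective hydrogenation of a trisubstituted enol lactone in the presence of a ketone, an uncertain catalyst-controlled step.
- *Comparison.* Step counts after the key step are similar. The chosen route sets C3 in the same operation that forms the ring, by an enantioselective deprotonation of a well-understood kind, and keeps the ketone masked throughout.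

**Alternative 3: benzannulation of a chiral hydroxy ynoate with a dioxygenated diene.**
- *Disconnection and key step.* The arene is cut at C4–C3a and C7–C7a and the lactone at O2–C1. Diene A8 would add across the triple bond of the (S)-configured silyloxy ynoate A9, one acetal methoxy group would be lost on aromatisation, and acidic removal of the C3 silyl group would let the hydroxyl close the lactone to give A7.
- *For it.* Polarity fixes the regiochemistry, and the free C5 phenol and the C7 methyl ether emerge directly without any phenol protecting group. A7 is a single desilylation away from the target. On both points it is stronger than the chosen route, which needs a silyl group on the phenol and two steps after the key step.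
- *Against it.* An internal ynoate branched at the adjacent carbon is a sluggish dienophile, while A8 is thermally and hydrolytically fragile, so the forcing conditions needed favour open-chain conjugate adducts and decomposition. The stereocentre of A9 sits at a propargylic position conjugated to the ester and can be lost through allenoate formation. A9 also requires a long linear sequence that includes a separate asymmetric alkynylation of an aldehyde bearing the ketone.
- *Comparison.* The chosen route offers shorter fragment syntheses (four steps or fewer each) and forms both ring carbon–carbon bonds and the C3 stereocentre in one operation.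

Key step: step 6

Remarks on the chemistry:
- Assumption: replacement of lithium by the aryne carbon at the oxygen-substituted carbanion is taken to occur with retention, as is usual for non-benzylic alpha-oxyalkyllithiums, so that (+)-sparteine leads to (3S). If it proved invertive, (−)-sparteine would be used and nothing else changes.
- Organolithium intermediates are drawn as monomeric, ligand-free formulas.

## Route

**Step 1**
Reactants: 1 10-bromodecan-1-ol; 2 N,N-diisopropylcarbamoyl chloride
Product: 4 10-bromodecyl N,N-diisopropylcarbamate, via sodium alkoxide 3 (not isolated)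
Conditions: NaH, THF, 0 °C → rt (1 added last to NaH and 2)
Reagents that add atoms: none
Why: Nucleophilic acyl substitution of the sodium alkoxide on the carbamoyl chloride should be much faster in THF than alkylation of the alkoxide by a primary bromide, so the bromide is kept. The hindered N,N-diisopropylcarbamate is the group that later directs the deprotonation and supplies C1.

**Step 2**
Reactants: 5 (S)-propylene oxide
Product: 6 (2S)-pent-4-yn-2-ol
Conditions: LiC≡CH·H2NCH2CH2NH2, DMSO, 0 °C → rt; then H2O
Reagents that add atoms: lithium acetylide–ethylenediamine complex, [Li]C#C.NCCN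
Why: SN2 opening of the epoxide by the acetylide at the unsubstituted carbon forms C11'–C12'. The C–O bond at the stereocentre is not broken, so the (S) configuration of 5 becomes C13' (S) unchanged.

**Step 3**
Reactants: 6 (2S)-pent-4-yn-2-ol
Product: 7 triisopropyl{[(2S)-pent-4-yn-2-yl]oxy}silane
Conditions: TIPSOTf, 2,6-lutidine, CH2Cl2, 0 °C → rt
Reagents that add atoms: triisopropylsilyl trifluoromethanesulfonate (TIPSOTf), CC(C)[Si](OS(=O)(=O)C(F)(F)F)(C(C)C)C(C)C
Why: Silylation of a secondary alcohol with the silyl triflate and a hindered pyridine base. The triisopropylsilyl ether should tolerate n-BuLi, s-BuLi and hot p-TsOH in the later steps.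

**Step 4**
Reactants: 7 triisopropyl{[(2S)-pent-4-yn-2-yl]oxy}silane; 4 10-bromodecyl N,N-diisopropylcarbamate
Product: 9 (14S)-14-(triisopropylsilyloxy)pentadec-11-yn-1-yl N,N-diisopropylcarbamate, via lithium acetylide 8 (not isolated)
Conditions: n-BuLi, THF, −78 → 0 °C; then 4, DMPU, 0 °C → rt
Reagents that add atoms: none
Why: SN2 alkylation of a lithium acetylide by a primary bromide in a dipolar cosolvent forms C9'–C10'. The hindered carbamate is inert to the acetylide and the stereocentre is remote from the reaction site.

**Step 5**
Reactants: 10 3-fluoro-5-methoxyphenol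
Product: 11 1-fluoro-3-methoxy-5-(triisopropylsilyloxy)benzene
Conditions: TIPSCl, imidazole, DMF, rt
Reagents that add atoms: chlorotriisopropylsilane (TIPSCl), CC(C)[Si](Cl)(C(C)C)C(C)C
Why: Imidazole-promoted silylation of the phenol. The bulky silyl ether resists alkyllithiums and shields both ring positions beside it, leaving the site between F and OMe as the only one open to metalation.

**Step 6**
Reactants: 9 (14S)-14-(triisopropylsilyloxy)pentadec-11-yn-1-yl N,N-diisopropylcarbamate; 11 1-fluoro-3-methoxy-5-(triisopropylsilyloxy)benzene
Product: 17 (3S)-7-methoxy-3-[(13S)-13-(triisopropylsilyloxy)tetradec-10-yn-1-yl]-5-(triisopropylsilyloxy)-2-benzofuran-1(3H)-one, via alpha-lithio carbamate 12 (not isolated), via fluoroaryllithium 13 (not isolated), via aryne 14 (not isolated), via aryllithium adduct 15 (not isolated), via hydroxy amide 16 (not isolated)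
Conditions: 9, (+)-sparteine, s-BuLi, Et2O, −78 °C; separately 11 (1.5 equiv), s-BuLi, THF, −78 °C; mix at −78 °C, then → −40 °C → rt; aq. HCl; crude, p-TsOH·H2O, PhMe, 90 °C
Reagents that add atoms: none
Why: Proposed new method: s-BuLi/(+)-sparteine removes the pro-R proton next to the carbamate oxygen of 9 to give the chelated, configurationally defined carbanion 12, while 11 is lithiated separately between F and OMe to give 13, which loses LiF on warming to aryne 14. Carbanion 12 is expected to add to the aryne carbon remote from OMe (C3–C3a), because the negative charge then develops at C7a beside the inductively withdrawing methoxy group; the aryllithium 15 so formed attacks its own carbamate carbonyl through a five-membered transition state (5-exo-trig, C7a–C1) and expels the benzylic alkoxide, a 1,4 oxygen-to-carbon carbamoyl shift. After aqueous acid, hydroxy amide 16 is heated with p-TsOH and the C3 hydroxyl closes the five-membered lactone by 5-exo-trig acyl substitution at the amide with loss of diisopropylamine, which leaves the C3–O bond untouched. The closest known reaction types are the sparteine-mediated lithiation–substitution of O-alkyl carbamates, the carbolithiation of arynes by alkyllithiums and the anionic homo-Fries rearrangement of ortho-lithiated O-benzyl carbamates to phthalide precursors; new is their union, with a chiral alpha-oxy carbanion as the aryne partner. The C3 stereocentre is set by reagent control in the deprotonation and is carried into the product if lithium is replaced stereospecifically; retention is assumed and leads from (R)-12 to (3S). Three selectivities are needed: lithiation of 11 only between F and OMe, secured by the two flanking heteroatoms and the bulky silyl ether; addition at the aryne carbon meta to OMe, secured by the polarisation of the aryne; and capture of 14 by 12 in preference to 13, which rests on the much higher nucleophilicity of the sp3 carbanion. The main uncertainty is whether 12 keeps its configuration at the temperature at which 13 loses LiF.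

**Step 7**
Reactants: 17 (3S)-7-methoxy-3-[(13S)-13-(triisopropylsilyloxy)tetradec-10-yn-1-yl]-5-(triisopropylsilyloxy)-2-benzofuran-1(3H)-one
Product: 18 (3S)-5-hydroxy-3-[(13S)-13-hydroxytetradec-10-yn-1-yl]-7-methoxy-2-benzofuran-1(3H)-one
Conditions: TBAF, AcOH, THF, 0 → 40 °C
Reagents that add atoms: none
Why: Fluoride-induced cleavage of the Si–O bonds removes the aryl silyl ether quickly and the secondary alkyl silyl ether more slowly. Acetic acid buffers the phenoxide and alkoxide so that the lactone and the C3–H bond should be left alone.

**Step 8**
Reactants: 18 (3S)-5-hydroxy-3-[(13S)-13-hydroxytetradec-10-yn-1-yl]-7-methoxy-2-benzofuran-1(3H)-one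
Product: 20 (3S)-5-hydroxy-3-[(13S)-13-hydroxy-10-oxotetradecyl]-7-methoxy-2-benzofuran-1(3H)-one, via dihydrofuran 19 (not isolated)
Conditions: Ph3PAuCl (5 mol %), AgOTf (5 mol %), THF/H2O, rt
Reagents that add atoms: water, O
Why: The cationic monovalent gold catalyst activates the alkyne and the C13' hydroxyl adds to C10' in a 5-endo-dig hydroalkoxylation (attack at C11' would need a four-membered ring), giving enol ether 19. Protonation and addition of water open 19 to the 1,4-hydroxy ketone, so the carbonyl is placed at C10' only and C13' is untouched.

## Compound list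

1 | 10-bromodecan-1-ol | OCCCCCCCCCCBr | starting material
2 | N,N-diisopropylcarbamoyl chloride | CC(C)N(C(C)C)C(=O)Cl | starting material
3 | sodium 10-bromodecan-1-olate | [Na+].[O-]CCCCCCCCCCBr | intermediate
4 | 10-bromodecyl N,N-diisopropylcarbamate | CC(C)N(C(C)C)C(=O)OCCCCCCCCCCBr | intermediate
5 | (S)-propylene oxide ((2S)-2-methyloxirane) | C[C@H]1CO1 | starting material
6 | (2S)-pent-4-yn-2-ol | C#CC[C@H](C)O | intermediate
7 | triisopropyl{[(2S)-pent-4-yn-2-yl]oxy}silane | C#CC[C@H](C)O[Si](C(C)C)(C(C)C)C(C)C | intermediate
8 | lithium acetylide of 7, [(4S)-4-(triisopropylsilyloxy)pent-1-yn-1-yl]lithium | [Li]C#CC[C@H](C)O[Si](C(C)C)(C(C)C)C(C)C | intermediate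
9 | (14S)-14-(triisopropylsilyloxy)pentadec-11-yn-1-yl N,N-diisopropylcarbamate | CC(C)N(C(C)C)C(=O)OCCCCCCCCCCC#CC[C@H](C)O[Si](C(C)C)(C(C)C)C(C)C | intermediate
10 | 3-fluoro-5-methoxyphenol | COc1cc(O)cc(F)c1 | starting material
11 | 1-fluoro-3-methoxy-5-(triisopropylsilyloxy)benzene | COc1cc(F)cc(O[Si](C(C)C)(C(C)C)C(C)C)c1 | intermediate
12 | [(1R,14S)-1-(N,N-diisopropylcarbamoyloxy)-14-(triisopropylsilyloxy)pentadec-11-yn-1-yl]lithium, formed as its (+)-sparteine complex | [Li][C@@H](OC(=O)N(C(C)C)C(C)C)CCCCCCCCCC#CC[C@H](C)O[Si](C(C)C)(C(C)C)C(C)C | intermediate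
13 | [2-fluoro-6-methoxy-4-(triisopropylsilyloxy)phenyl]lithium | COc1cc(O[Si](C(C)C)(C(C)C)C(C)C)cc(F)c1[Li] | intermediate
14 | 3-methoxy-5-(triisopropylsilyloxy)benzyne (1,2-didehydrobenzene) | COC1=CC(O[Si](C(C)C)(C(C)C)C(C)C)=CC#C1 | intermediate
15 | {2-[(1S,14S)-1-(N,N-diisopropylcarbamoyloxy)-14-(triisopropylsilyloxy)pentadec-11-yn-1-yl]-6-methoxy-4-(triisopropylsilyloxy)phenyl}lithium | COc1cc(O[Si](C(C)C)(C(C)C)C(C)C)cc([C@@H](OC(=O)N(C(C)C)C(C)C)CCCCCCCCCC#CC[C@H](C)O[Si](C(C)C)(C(C)C)C(C)C)c1[Li] | intermediate
16 | 2-[(1S,14S)-1-hydroxy-14-(triisopropylsilyloxy)pentadec-11-yn-1-yl]-6-methoxy-N,N-diisopropyl-4-(triisopropylsilyloxy)benzamide | COc1cc(O[Si](C(C)C)(C(C)C)C(C)C)cc([C@@H](O)CCCCCCCCCC#CC[C@H](C)O[Si](C(C)C)(C(C)C)C(C)C)c1C(=O)N(C(C)C)C(C)C | intermediate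
17 | (3S)-7-methoxy-3-[(13S)-13-(triisopropylsilyloxy)tetradec-10-yn-1-yl]-5-(triisopropylsilyloxy)-2-benzofuran-1(3H)-one | COc1cc(O[Si](C(C)C)(C(C)C)C(C)C)cc2c1C(=O)O[C@H]2CCCCCCCCCC#CC[C@H](C)O[Si](C(C)C)(C(C)C)C(C)C | intermediate
18 | (3S)-5-hydroxy-3-[(13S)-13-hydroxytetradec-10-yn-1-yl]-7-methoxy-2-benzofuran-1(3H)-one | COc1cc(O)cc2c1C(=O)O[C@H]2CCCCCCCCCC#CC[C@H](C)O | intermediate
19 | (3S)-5-hydroxy-7-methoxy-3-{9-[(2S)-2-methyl-2,3-dihydrofuran-5-yl]nonyl}-2-benzofuran-1(3H)-one | COc1cc(O)cc2c1C(=O)O[C@H]2CCCCCCCCCC1=CC[C@H](C)O1 | intermediate
20 | (3S)-5-hydroxy-3-[(13S)-13-hydroxy-10-oxotetradecyl]-7-methoxy-2-benzofuran-1(3H)-one | COc1cc(O)cc2c1C(=O)O[C@H]2CCCCCCCCCC(=O)CC[C@H](C)O | target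

## Step count and least certain steps

Total step count: 8. Longest linear sequence: 6 steps (steps 2, 3, 4, 6, 7, 8, from 5 to 20).

**Step 6 (key step, new method).**
- *Most likely failure.* Decomposition or loss of configuration of carbanion 12 (1,2-carbamoyl shift, racemisation) before the aryne is released, because LiF elimination from 13 needs warming towards −40 °C, near the limit to which such carbanions hold. In addition, the aryne may be captured by 13 instead of 12, and the stereochemical course of the substitution is not known.
- *Fallback (known chemistry).* It sets out from 9 and returns at 17.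
  - 4-Hydroxy-2-methoxybenzoic acid F1 is converted with diethylamine, EDC·HCl and HOBt into N,N-diethyl-4-hydroxy-2-methoxybenzamide F2, and silylated (TIPSCl, imidazole) to N,N-diethyl-2-methoxy-4-(triisopropylsilyloxy)benzamide F3.
  - Amide-directed ortho-lithiation of F3 (s-BuLi, TMEDA, THF, −78 °C) and quenching with 2-isopropoxy-4,4,5,5-tetramethyl-1,3,2-dioxaborolane should give the aryl boronic ester N,N-diethyl-2-methoxy-6-(4,4,5,5-tetramethyl-1,3,2-dioxaborolan-2-yl)-4-(triisopropylsilyloxy)benzamide F4.
  - Carbamate 9 is deprotonated exactly as in step 6 (s-BuLi, (+)-sparteine, Et2O, −78 °C) and carbanion 12 is trapped at −78 °C with F4. The 1,2-aryl shift of the boronate complex (MgBr2·OEt2, MeOH, warming) expels the carbamate and should give the secondary benzylic boronic ester N,N-diethyl-2-methoxy-6-[(1S,14S)-1-(pinacolboryl)-14-(triisopropylsilyloxy)pentadec-11-yn-1-yl]-4-(triisopropylsilyloxy)benzamide F5.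
  - Oxidation with NaBO3·4H2O in THF/H2O gives N,N-diethyl-2-[(1S,14S)-1-hydroxy-14-(triisopropylsilyloxy)pentadec-11-yn-1-yl]-6-methoxy-4-(triisopropylsilyloxy)benzamide F6, and p-TsOH·H2O in toluene closes the lactone to 17.
  - Borylation with retention, migration with inversion and oxidation with retention lead from (R)-12 to the (S) carbinol, so the same sparteine enantiomer serves. Everything happens at −78 °C and no aryne is involved.

**Step 7.**
- *Most likely failure.* Slow cleavage of the hindered secondary silyl ether, so that long exposure to fluoride brings base-induced epimerisation at C3 or opening of the lactone.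
- *Fallback.* It sets out from 17 and returns at 20, changing the order of events. HF·pyridine in THF/pyridine removes only the alkyl silyl ether under acidic conditions to give (3S)-3-[(13S)-13-hydroxytetradec-10-yn-1-yl]-7-methoxy-5-(triisopropylsilyloxy)-2-benzofuran-1(3H)-one F7. The gold-catalysed hydration of step 8 is carried out on F7 to give (3S)-3-[(13S)-13-hydroxy-10-oxotetradecyl]-7-methoxy-5-(triisopropylsilyloxy)-2-benzofuran-1(3H)-one F8. The labile aryl silyl ether is then removed by a short treatment with TBAF/AcOH at 0 °C to give 20.

**Step 8.**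
- *Most likely failure.* Hydration without participation of the hydroxyl group (loss of regiocontrol, carbonyl at C11'), stalling at the cyclic enol ether stage, or slowing of the cationic catalyst by the free phenol.
- *Fallback.* It sets out from 18 and returns at 20, replacing hydroalkoxylation by a silicon-tethered hydrosilylation and oxidation. Both hydroxyl groups are silylated with 1,1,3,3-tetramethyldisilazane to (3S)-5-(dimethylsilyloxy)-3-[(13S)-13-(dimethylsilyloxy)tetradec-10-yn-1-yl]-7-methoxy-2-benzofuran-1(3H)-one F9. [Cp*Ru(MeCN)3]PF6 in dilute CH2Cl2 should effect the intramolecular endo-dig hydrosilylation that puts silicon on C10', giving the six-membered siloxane (3S)-5-(dimethylsilyloxy)-7-methoxy-3-{9-[(6S)-2,2,6-trimethyl-5,6-dihydro-2H-1,2-oxasilin-3-yl]nonyl}-2-benzofuran-1(3H)-one F10. Tamao–Fleming oxidation (KF, KHCO3, H2O2, THF/MeOH) converts the C10'–Si bond into the ketone, frees the C13' hydroxyl and cleaves the aryl silyl ether, giving 20.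

**Step 1.**
- *Most likely failure.* Alkylation of the alkoxide by the primary bromide of a second molecule (ether formation, oligomers) in competition with the slow acylation by the hindered carbamoyl chloride.
- *Fallback.* It sets out from 1 and returns at 9, introducing the carbamate only after the bromide has been consumed. Bromo alcohol 1 is protected with 3,4-dihydro-2H-pyran and PPTS as 2-[(10-bromodecyl)oxy]oxane F11. Lithium acetylide 8 is alkylated with F11 (THF, DMPU) to triisopropyl{[(2S)-15-(oxan-2-yloxy)pentadec-4-yn-2-yl]oxy}silane F12. The acetal is removed with PPTS in MeOH to give (14S)-14-(triisopropylsilyloxy)pentadec-11-yn-1-ol F13, which is carbamoylated with 2 and Et3N in refluxing CH2Cl2 to give 9.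

## Further compounds

F1 | step 6 | 4-hydroxy-2-methoxybenzoic acid | COc1cc(O)ccc1C(=O)O
F2 | step 6 | N,N-diethyl-4-hydroxy-2-methoxybenzamide | CCN(CC)C(=O)c1ccc(O)cc1OC
F3 | step 6 | N,N-diethyl-2-methoxy-4-(triisopropylsilyloxy)benzamide | CCN(CC)C(=O)c1ccc(O[Si](C(C)C)(C(C)C)C(C)C)cc1OC
F4 | step 6 | N,N-diethyl-2-methoxy-6-(4,4,5,5-tetramethyl-1,3,2-dioxaborolan-2-yl)-4-(triisopropylsilyloxy)benzamide | CCN(CC)C(=O)c1c(OC)cc(O[Si](C(C)C)(C(C)C)C(C)C)cc1B1OC(C)(C)C(C)(C)O1
F5 | step 6 | N,N-diethyl-2-methoxy-6-[(1S,14S)-1-(pinacolboryl)-14-(triisopropylsilyloxy)pentadec-11-yn-1-yl]-4-(triisopropylsilyloxy)benzamide | CCN(CC)C(=O)c1c(OC)cc(O[Si](C(C)C)(C(C)C)C(C)C)cc1[C@@H](B1OC(C)(C)C(C)(C)O1)CCCCCCCCCC#CC[C@H](C)O[Si](C(C)C)(C(C)C)C(C)C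
F6 | step 6 | N,N-diethyl-2-[(1S,14S)-1-hydroxy-14-(triisopropylsilyloxy)pentadec-11-yn-1-yl]-6-methoxy-4-(triisopropylsilyloxy)benzamide | CCN(CC)C(=O)c1c(OC)cc(O[Si](C(C)C)(C(C)C)C(C)C)cc1[C@@H](O)CCCCCCCCCC#CC[C@H](C)O[Si](C(C)C)(C(C)C)C(C)C
F7 | step 7 | (3S)-3-[(13S)-13-hydroxytetradec-10-yn-1-yl]-7-methoxy-5-(triisopropylsilyloxy)-2-benzofuran-1(3H)-one | COc1cc(O[Si](C(C)C)(C(C)C)C(C)C)cc2c1C(=O)O[C@H]2CCCCCCCCCC#CC[C@H](C)O
F8 | step 7 | (3S)-3-[(13S)-13-hydroxy-10-oxotetradecyl]-7-methoxy-5-(triisopropylsilyloxy)-2-benzofuran-1(3H)-one | COc1cc(O[Si](C(C)C)(C(C)C)C(C)C)cc2c1C(=O)O[C@H]2CCCCCCCCCC(=O)CC[C@H](C)O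
F9 | step 8 | (3S)-5-(dimethylsilyloxy)-3-[(13S)-13-(dimethylsilyloxy)tetradec-10-yn-1-yl]-7-methoxy-2-benzofuran-1(3H)-one | COc1cc(O[SiH](C)C)cc2c1C(=O)O[C@H]2CCCCCCCCCC#CC[C@H](C)O[SiH](C)C
F10 | step 8 | (3S)-5-(dimethylsilyloxy)-7-methoxy-3-{9-[(6S)-2,2,6-trimethyl-5,6-dihydro-2H-1,2-oxasilin-3-yl]nonyl}-2-benzofuran-1(3H)-one | COc1cc(O[SiH](C)C)cc2c1C(=O)O[C@H]2CCCCCCCCCC1=CC[C@H](C)O[Si]1(C)C
F11 | step 1 | 2-[(10-bromodecyl)oxy]oxane (mixture at the acetal carbon) | BrCCCCCCCCCCOC1CCCCO1
F12 | step 1 | triisopropyl{[(2S)-15-(oxan-2-yloxy)pentadec-4-yn-2-yl]oxy}silane (mixture at the acetal carbon) | C1CCC(OCCCCCCCCCCC#CC[C@H](C)O[Si](C(C)C)(C(C)C)C(C)C)OC1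
F13 | step 1 | (14S)-14-(triisopropylsilyloxy)pentadec-11-yn-1-ol | OCCCCCCCCCCC#CC[C@H](C)O[Si](C(C)C)(C(C)C)C(C)C
A1 | alternative 1 | (3S)-3-[(13S)-13-(tert-butyldimethylsilyloxy)-10-oxotetradecyl]-7-iodo-5-(4,4,5,5-tetramethyl-1,3,2-dioxaborolan-2-yl)-2-benzofuran-1(3H)-one | Ic1cc(B2OC(C)(C)C(C)(C)O2)cc2c1C(=O)O[C@H]2CCCCCCCCCC(=O)CC[C@H](C)O[Si](C)(C)C(C)(C)C
A2 | alternative 1 | (3S,16S)-16-(tert-butyldimethylsilyloxy)-13-oxoheptadec-1-yn-3-yl 3-iodoprop-2-ynoate | IC#CC(=O)O[C@H](C#C)CCCCCCCCCC(=O)CC[C@H](C)O[Si](C)(C)C(C)(C)C
A3 | alternative 1 | 2-ethynyl-4,4,5,5-tetramethyl-1,3,2-dioxaborolane | C#CB1OC(C)(C)C(C)(C)O1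
A4 | alternative 2 | (3Z)-3-[(13S)-13-(tert-butyldimethylsilyloxy)-10-oxotetradecylidene]-7-methoxy-5-(triisopropylsilyloxy)-2-benzofuran-1(3H)-one | COc1cc(O[Si](C(C)C)(C(C)C)C(C)C)cc2c1C(=O)O/C2=C\CCCCCCCCC(=O)CC[C@H](C)O[Si](C)(C)C(C)(C)C
A5 | alternative 2 | 2-bromo-6-methoxy-4-(triisopropylsilyloxy)benzoic acid | COc1cc(O[Si](C(C)C)(C(C)C)C(C)C)cc(Br)c1C(=O)O
A6 | alternative 2 | (14S)-14-(tert-butyldimethylsilyloxy)pentadec-1-yn-11-one | C#CCCCCCCCCC(=O)CC[C@H](C)O[Si](C)(C)C(C)(C)C
A7 | alternative 3 | (3S)-3-[(13S)-13-(tert-butyldimethylsilyloxy)-10-oxotetradecyl]-5-hydroxy-7-methoxy-2-benzofuran-1(3H)-one | COc1cc(O)cc2c1C(=O)O[C@H]2CCCCCCCCCC(=O)CC[C@H](C)O[Si](C)(C)C(C)(C)C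
A8 | alternative 3 | 1,1-dimethoxy-3-(trimethylsilyloxy)buta-1,3-diene | COC(OC)=CC(=C)O[Si](C)(C)C
A9 | alternative 3 | methyl (4S,17S)-17-(tert-butyldimethylsilyloxy)-14-oxo-4-(triethylsilyloxy)octadec-2-ynoate (triethylsilyl chosen as the more labile C4 silyl group) | COC(=O)C#C[C@@H](O[Si](CC)(CC)CC)CCCCCCCCCC(=O)CC[C@H](C)O[Si](C)(C)C(C)(C)C
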